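**Retrosynthetic overview**
- The C-12 acetate and the C-7=C-8 alkene come last, from an aldol adduct of a 2-bromo-4-hydroxy-4-octenylcyclopent-2-enone with methyl (E)-7-oxohept-5-enoate (made by cross-metathesis).
- The bromo-enone comes from a ring silyl enol ether carrying a sulfoxide at C-11: NBS puts bromine on C-10, then sulfoxide syn-elimination gives C-10=C-11.
- Key disconnection C-11–C-12 (with C-8–C-9): Brook-rearrangement [3+2] annulation of a methyl-ketone enolate (C-8, C-12, lower chain) with a β-sulfinyl acryloylsilane (C-9 to C-11). The siloxyallyl anion, a homoenolate of the C-9 ketone, attacks the C-12 ketone, and the sulfoxide controls C-12.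
- The enolate comes regiospecifically from an enol acetate made from (Z)-oct-2-en-1-ol; the acylsilane comes from methoxyallene and menthyl p-toluenesulfinate.
- Ring order: the single carbocycle is formed in the annulation; no other ring is made.

Assumption: positions use prostanoid numbering (C-1 ester carbon, C-9 ring ketone, C-12 carbinol carbon), and one calibration run of step 6 settles the choice of sulfinate enantiomer (both are commercial).

**Route**

Step 1
Reactants: 1 (2Z)-oct-2-en-1-ol
Product: 2 (2Z)-1-bromooct-2-ene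
Conditions: CBr4, PPh3, CH2Cl2, 0 °C
Reagents that add atoms: carbon tetrabromide BrC(Br)(Br)Br
Why: Appel bromination displaces the alkoxyphosphonium by SN2 under neutral conditions, so the Z alkene is kept and no allylic transposition occurs.

Step 2
Reactants: 2 (2Z)-1-bromooct-2-ene; 3 ethynylmagnesium bromide
Product: 4 (4Z)-dec-4-en-1-yne
Conditions: CuCl (10 mol %), THF, 0 °C to rt
Reagents that add atoms: none
Why: copper-catalysed cross-coupling of an alkynyl Grignard reagent with a primary allylic bromide gives the skipped enyne by SN2 substitution with retention of the Z geometry.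

Step 3
Reactants: 4 (4Z)-dec-4-en-1-yne
Product: 5 (4Z)-deca-1,4-dien-2-yl acetate
Conditions: AcOH, [RuCl2(p-cymene)]2 (1 mol %), P(2-furyl)3, Na2CO3 (cat.), toluene, 50 °C
Reagents that add atoms: acetic acid CC(=O)O
Why: ruthenium-catalysed Markovnikov hydro-acyloxylation of the terminal alkyne fixes the enol double bond on the methyl side, which deprotonation of the β,γ-unsaturated ketone (more acidic at the allylic CH2) could not do.

Step 4
Reactants: 6 methoxyallene
Product: 8 tert-butyl(1-methoxypropa-1,2-dien-1-yl)dimethylsilane, via lithiated methoxyallene 7 (not isolated)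
Conditions: n-BuLi, THF, −78 °C; TBSCl, −78 °C to rt
Reagents that add atoms: tert-butyldimethylsilyl chloride CC(C)(C)[Si](C)(C)Cl
Why: α-metalation of an alkoxyallene: the allenyl hydrogen next to oxygen is the most acidic and the lithioallene is silylated at that carbon.

Step 5
Reactants: 8 tert-butyl(1-methoxypropa-1,2-dien-1-yl)dimethylsilane; 9 menthyl 4-methylbenzenesulfinate (the enantiomer that leads to (1S,2R)-16)
Product: 12 (2E)-1-[tert-butyl(dimethyl)silyl]-3-(4-methylbenzenesulfinyl)prop-2-en-1-one, via lithiated silylallene 10 (not isolated), via allenyl sulfoxide 11 (not isolated)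
Conditions: n-BuLi, THF, −78 °C; cannulate into 9, THF, −90 °C; then 1 M aq. HCl, THF, 0 °C
Reagents that add atoms: water O
Why: Andersen sulfinate substitution by the C-3-lithiated silyl allenyl ether proceeds with inversion at sulfur to give the sulfoxide, and acid hydrolysis of the allenyl enol ether unmasks the conjugated acylsilane, which settles as the E isomer.

Step 6
Reactants: 5 (4Z)-deca-1,4-dien-2-yl acetate; 12 (2E)-1-[tert-butyl(dimethyl)silyl]-3-(4-methylbenzenesulfinyl)prop-2-en-1-one
Product: 16 (1S,2R)-4-[tert-butyl(dimethyl)silyl]oxy-2-(4-methylbenzenesulfinyl)-1-[(2Z)-oct-2-en-1-yl]cyclopent-3-en-1-ol, via lithium enolate 13 (not isolated), via silyl lithium alkoxide 14 (not isolated), via siloxyallyl lithium 15 (not isolated)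
Conditions: 5, MeLi (2.0 equiv), THF, 0 °C; then 12, −80 to −30 °C; AcOH, −78 °C; chromatography on Et3N-deactivated silica at 0 °C
Reagents that add atoms: none
Why: Proposed new method: enolate 13 (House cleavage of the enol acetate) adds to the acylsilane carbonyl, alkoxide 14 undergoes 1,2-Brook rearrangement, and the sulfinyl-stabilised siloxyallyl anion 15 (a homoenolate of the C-9 ketone, nucleophilic at C-11, normally an electrophilic enone β-carbon) closes 5-exo onto the C-12 ketone (also normally electrophilic); with Li bridging the sulfinyl and ketone oxygens, the p-tolyl group on the far face and the sulfur lone pair eclipsing C-10 (allylic strain), C-12 is delivered syn to the S–O bond, so the sulfoxide enantiomer matched to the required C-12 configuration gives the (1S,2R) adduct with hydroxyl cis to sulfur, and minor diastereomers are removed by chromatography so that the sulfur auxiliary fixes C-12; the closest known reactions are the Brook rearrangement-mediated [3+2] annulation of β-phenylthio- and β-silyl-acryloylsilanes with methyl ketone enolates and the addition of chiral α-sulfinyl carbanions (sulfinylpropionate homoenolate equivalents) to carbonyl compounds.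

Step 7
Reactants: 16 (1S,2R)-4-[tert-butyl(dimethyl)silyl]oxy-2-(4-methylbenzenesulfinyl)-1-[(2Z)-oct-2-en-1-yl]cyclopent-3-en-1-ol
Product: 18 (4S)-2-bromo-4-hydroxy-4-[(2Z)-oct-2-en-1-yl]cyclopent-2-en-1-one, via bromo sulfinyl ketone 17 (not isolated)
Conditions: NBS (1.05 equiv), THF, −78 °C; then pyridine, 45 °C
Reagents that add atoms: N-bromosuccinimide O=C1CCC(=O)N1Br
Why: electrophilic bromination of the silyl enol ether puts bromine regiospecifically on C-10 (the Z alkene and the sulfoxide do not react with NBS at −78 °C), and the β-keto sulfoxide then undergoes thermal syn-elimination through its only β-hydrogen (C-10–H), giving the C-10=C-11 enone with bromine retained and C-12 untouched.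

Step 8
Reactants: 19 methyl hex-5-enoate; 20 (2E)-but-2-enal
Product: 21 methyl (5E)-7-oxohept-5-enoate
Conditions: second-generation Grubbs catalyst (2 mol %), CH2Cl2, 40 °C
Reagents that add atoms: none
Why: olefin cross-metathesis of a terminal alkene with an excess of the enal gives the E-configured α,β-unsaturated aldehyde and is driven by loss of propene.

Step 9
Reactants: 18 (4S)-2-bromo-4-hydroxy-4-[(2Z)-oct-2-en-1-yl]cyclopent-2-en-1-one; 21 methyl (5E)-7-oxohept-5-enoate
Product: 23 methyl (5E)-7-[(5S)-3-bromo-5-hydroxy-5-[(2Z)-oct-2-en-1-yl]-2-oxocyclopent-3-en-1-yl]-7-hydroxyhept-5-enoate (C-7/C-8 diastereomer mixture), via dilithium alkoxide enolate 22 (not isolated)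
Conditions: LiN(i-Pr)2 (2.2 equiv), THF, −78 °C; 21, −78 °C; AcOH, −78 °C
Reagents that add atoms: none
Why: directed lithium-enolate aldol addition: C-8 is the only enolisable carbon, the tertiary hydroxyl is held as a lithium alkoxide (a non-leaving group, so no β-elimination to a cyclopentadienone) and the enolate adds 1,2 to the enal; the new C-7 and C-8 centres are erased in step 10.

Step 10
Reactants: 23 methyl (5E)-7-[(5S)-3-bromo-5-hydroxy-5-[(2Z)-oct-2-en-1-yl]-2-oxocyclopent-3-en-1-yl]-7-hydroxyhept-5-enoate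
Product: 26 methyl (5E,7E)-7-[(5R)-5-acetoxy-3-bromo-5-[(2Z)-oct-2-en-1-yl]-2-oxocyclopent-3-en-1-ylidene]hept-5-enoate, via allylic acetate 24 (not isolated), via hydroxy dienone 25 (not isolated)
Conditions: Ac2O, Et3N, DMAP, CH2Cl2, 0 °C to rt; chromatography
Reagents that add atoms: acetic anhydride CC(=O)OC(C)=O
Why: acetylation of the secondary allylic alcohol and E1cB loss of acetate through the C-8 enolate complete the aldol condensation, with the 7E dienone (chain anti to the ketone) expected as the major isomer and any 7Z isomer removed by chromatography; DMAP-catalysed acylation of the tertiary alcohol then gives the target, and C-12 keeps its configuration because no bond to it is broken.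

**Compound list**
1 | (2Z)-oct-2-en-1-ol | CCCCC/C=C\CO | starting material
2 | (2Z)-1-bromooct-2-ene | CCCCC/C=C\CBr | intermediate
3 | ethynylmagnesium bromide | C#C[Mg]Br | starting material
4 | (4Z)-dec-4-en-1-yne | CCCCC/C=C\CC#C | intermediate
5 | (4Z)-deca-1,4-dien-2-yl acetate | CCCCC/C=C\CC(=C)OC(C)=O | intermediate
6 | methoxyallene (1-methoxypropa-1,2-diene) | COC=C=C | starting material
7 | 1-lithio-1-methoxypropa-1,2-diene | COC([Li])=C=C | intermediate
8 | tert-butyl(1-methoxypropa-1,2-dien-1-yl)dimethylsilane | COC(=C=C)[Si](C)(C)C(C)(C)C | intermediate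
9 | menthyl 4-methylbenzenesulfinate (one enantiomer of the crystalline Andersen diastereomer; its stereocentres, and the sulfur centre of 11, 12 and 14–17, are left unspecified in the SMILES) | CC1CCC(C(C1)OS(=O)c1ccc(C)cc1)C(C)C | starting material
10 | tert-butyl(3-lithio-1-methoxypropa-1,2-dien-1-yl)dimethylsilane | COC(=C=C[Li])[Si](C)(C)C(C)(C)C | intermediate
11 | tert-butyl[1-methoxy-3-(4-methylbenzenesulfinyl)propa-1,2-dien-1-yl]dimethylsilane (allene axis unassigned) | COC(=C=CS(=O)c1ccc(C)cc1)[Si](C)(C)C(C)(C)C | intermediate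
12 | (2E)-1-[tert-butyl(dimethyl)silyl]-3-(4-methylbenzenesulfinyl)prop-2-en-1-one | CC(C)(C)[Si](C)(C)C(=O)/C=C/S(=O)c1ccc(C)cc1 | intermediate
13 | lithium (4Z)-deca-1,4-dien-2-olate | [Li]OC(=C)C/C=C\CCCCC | intermediate
14 | lithium (1E,7Z)-3-[tert-butyl(dimethyl)silyl]-1-(4-methylbenzenesulfinyl)-5-oxotrideca-1,7-dien-3-olate (C-3 epimers) | CCCCC/C=C\CC(=O)CC(O[Li])(/C=C/S(=O)c1ccc(C)cc1)[Si](C)(C)C(C)(C)C | intermediate
15 | (2E,7Z)-3-[tert-butyl(dimethyl)silyl]oxy-1-lithio-1-(4-methylbenzenesulfinyl)trideca-2,7-dien-5-one | CCCCC/C=C\CC(=O)C/C(O[Si](C)(C)C(C)(C)C)=C\C([Li])S(=O)c1ccc(C)cc1 | intermediate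
16 | (1S,2R)-4-[tert-butyl(dimethyl)silyl]oxy-2-(4-methylbenzenesulfinyl)-1-[(2Z)-oct-2-en-1-yl]cyclopent-3-en-1-ol | CCCCC/C=C\C[C@]1(O)CC(O[Si](C)(C)C(C)(C)C)=C[C@H]1S(=O)c1ccc(C)cc1 | intermediate
17 | (3S,4S)-2-bromo-4-hydroxy-3-(4-methylbenzenesulfinyl)-4-[(2Z)-oct-2-en-1-yl]cyclopentan-1-one (C-2 epimers) | CCCCC/C=C\C[C@]1(O)CC(=O)C(Br)[C@H]1S(=O)c1ccc(C)cc1 | intermediate
18 | (4S)-2-bromo-4-hydroxy-4-[(2Z)-oct-2-en-1-yl]cyclopent-2-en-1-one | CCCCC/C=C\C[C@@]1(O)C=C(Br)C(=O)C1 | intermediate
19 | methyl hex-5-enoate | C=CCCCC(=O)OC | starting material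
20 | (2E)-but-2-enal | C/C=C/C=O | starting material
21 | methyl (5E)-7-oxohept-5-enoate | COC(=O)CCC/C=C/C=O | intermediate
22 | dilithium (1S)-3-bromo-1-[(2Z)-oct-2-en-1-yl]cyclopenta-2,4-diene-1,4-diolate | CCCCC/C=C\C[C@@]1(O[Li])C=C(Br)C(O[Li])=C1 | intermediate
23 | methyl (5E)-7-[(5S)-3-bromo-5-hydroxy-5-[(2Z)-oct-2-en-1-yl]-2-oxocyclopent-3-en-1-yl]-7-hydroxyhept-5-enoate (C-7/C-8 diastereomer mixture) | CCCCC/C=C\C[C@@]1(O)C=C(Br)C(=O)C1C(O)/C=C/CCCC(=O)OC | intermediate
24 | methyl (5E)-7-acetoxy-7-[(5S)-3-bromo-5-hydroxy-5-[(2Z)-oct-2-en-1-yl]-2-oxocyclopent-3-en-1-yl]hept-5-enoate | CCCCC/C=C\C[C@@]1(O)C=C(Br)C(=O)C1C(OC(C)=O)/C=C/CCCC(=O)OC | intermediate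
25 | methyl (5E,7E)-7-[(5R)-3-bromo-5-hydroxy-5-[(2Z)-oct-2-en-1-yl]-2-oxocyclopent-3-en-1-ylidene]hept-5-enoate (same spatial arrangement as 18; the descriptor changes with the CIP ranking of C-8) | CCCCC/C=C\C[C@@]1(O)C=C(Br)C(=O)/C1=C/C=C/CCCC(=O)OC | intermediate
26 | methyl (5E,7E)-7-[(5R)-5-acetoxy-3-bromo-5-[(2Z)-oct-2-en-1-yl]-2-oxocyclopent-3-en-1-ylidene]hept-5-enoate | CCCCC/C=C\C[C@@]1(OC(C)=O)C=C(Br)C(=O)/C1=C/C=C/CCCC(=O)OC | target

**Step count and risks**

Total step count: 10. Longest linear sequence: 7 steps (steps 1, 2, 3, 6, 7, 9, 10, from 1).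

Steps most likely to fail:

Step 6. The enolate may add in conjugate fashion to the sulfinyl enone, the allyl anion may be quenched by the acidic C-13 protons before it cyclises, or the face selectivity may be low. The fallback sets out from 8 and 5 and comes back at 18. Compound 8 is lithiated (n-BuLi), silylated with Me3SiCl and hydrolysed with dilute HCl to (2E)-1-[tert-butyl(dimethyl)silyl]-3-(trimethylsilyl)prop-2-en-1-one F1. Enolate 13 from 5 and F1 give, by the precedented β-silyl form of the annulation, racemic 4-[tert-butyl(dimethyl)silyl]oxy-1-[(2Z)-oct-2-en-1-yl]-2-(trimethylsilyl)cyclopent-3-en-1-ol F2. NBS (bromination of the enol ether, then loss of Me3SiBr) converts F2 into racemic 4-hydroxy-4-[(2Z)-oct-2-en-1-yl]cyclopent-2-en-1-one F3. Nucleophilic epoxidation (H2O2, NaOH, MeOH, 0 °C; only the enone reacts) gives racemic 2,3-epoxy-4-hydroxy-4-[(2Z)-oct-2-en-1-yl]cyclopentan-1-one F4. Aqueous HBr in acetone opens the epoxide at C-10 and dehydrates to racemic 2-bromo-4-hydroxy-4-[(2Z)-oct-2-en-1-yl]cyclopent-2-en-1-one F5. F5 is resolved by preparative chromatography on an amylose tris(3,5-dimethylphenylcarbamate) phase; its S enantiomer is 18.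

Step 5. The lithiated allene may deprotonate the acidic allenyl sulfoxide as it forms, or attack the product sulfoxide. The fallback sets out from 8 and comes back at 12. Compound 8 is lithiated, sulfenylated with di-p-tolyl disulfide and hydrolysed with dilute HCl to (2E)-1-[tert-butyl(dimethyl)silyl]-3-[(4-methylphenyl)sulfanyl]prop-2-en-1-one F6. Enantioselective sulfoxidation of F6 (Ti(O-i-Pr)4, the diethyl tartrate enantiomer that delivers the sulfur configuration needed in step 6, H2O, cumene hydroperoxide, CH2Cl2, −20 °C), with recrystallisation to raise the enantiomeric purity, gives 12. The stereocentre at sulfur is then made by oxidation and not by substitution.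

Step 7. The allylic sulfoxide may rearrange [2,3] and collapse to the bromine-free enone before bromination, or the sulfenic acid may interfere. The fallback sets out from 16 and comes back at 18. Compound 16 is treated with 1 M HCl in THF and warmed; enol ether hydrolysis and sulfoxide elimination give (4S)-4-hydroxy-4-[(2Z)-oct-2-en-1-yl]cyclopent-2-en-1-one F7. Epoxidation with H2O2 and NaOH in MeOH gives (4S)-2,3-epoxy-4-hydroxy-4-[(2Z)-oct-2-en-1-yl]cyclopentan-1-one F8. Aqueous HBr opens the epoxide at C-10 and dehydrates to 18, so bromine arrives by epoxide opening and not by enol ether bromination.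

Further compounds
F1 | step 6 | (2E)-1-[tert-butyl(dimethyl)silyl]-3-(trimethylsilyl)prop-2-en-1-one | CC(C)(C)[Si](C)(C)C(=O)/C=C/[Si](C)(C)C
F2 | step 6 | racemic 4-[tert-butyl(dimethyl)silyl]oxy-1-[(2Z)-oct-2-en-1-yl]-2-(trimethylsilyl)cyclopent-3-en-1-ol | CCCCC/C=C\CC1(O)CC(O[Si](C)(C)C(C)(C)C)=CC1[Si](C)(C)C
F3 | step 6 | racemic 4-hydroxy-4-[(2Z)-oct-2-en-1-yl]cyclopent-2-en-1-one | CCCCC/C=C\CC1(O)C=CC(=O)C1
F4 | step 6 | racemic 2,3-epoxy-4-hydroxy-4-[(2Z)-oct-2-en-1-yl]cyclopentan-1-one | CCCCC/C=C\CC1(O)CC(=O)C2OC12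
F5 | step 6 | racemic 2-bromo-4-hydroxy-4-[(2Z)-oct-2-en-1-yl]cyclopent-2-en-1-one | CCCCC/C=C\CC1(O)C=C(Br)C(=O)C1
F6 | step 5 | (2E)-1-[tert-butyl(dimethyl)silyl]-3-[(4-methylphenyl)sulfanyl]prop-2-en-1-one | CC(C)(C)[Si](C)(C)C(=O)/C=C/Sc1ccc(C)cc1
F7 | step 7 | (4S)-4-hydroxy-4-[(2Z)-oct-2-en-1-yl]cyclopent-2-en-1-one | CCCCC/C=C\C[C@@]1(O)C=CC(=O)C1
F8 | step 7 | (4S)-2,3-epoxy-4-hydroxy-4-[(2Z)-oct-2-en-1-yl]cyclopentan-1-one | CCCCC/C=C\C[C@@]1(O)C2OC2C(=O)C1
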